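(Readings and results come from a simulation for substances that don't exist; the scatter is artificial.)

I start from the time of reading: 10 min for blue and ochre, where tube and closed flask give L and Q one history, and mean residence times of 10 min in red and 50.0 min in teal. Against these I set the times the earlier runs show.

| flask | Z | remark | time |
|---|---|---|---|
| ash | 0.60 M | run made earlier |  |
| alder | 0.40 M | run made earlier |  |
| maple | 0.90 M | run made earlier |  |
| red | 0.60 M | one stirred flow tank at steady state, fed with the mixture as stated, mean residence time 10 min |  |
| blue | 0.60 M | a tube with plug flow, the mixed feed as stated, residence time 10 min | 10 min |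
| ochre | 0.60 M | everything together in a closed stirred flask, run for 10 min | 10 min |
| teal | 0.60 M | one stirred flow tank at steady state, fed with the mixture as stated, mean residence time 50.0 min |  |

- ash (time / min: L / %, Q / %): 0.500: 5.6, 0.3; 0.833: 9.3, 0.8; 1.33: 11.8, 1.3; 2.00: 14.9, 2.7; 4.00: 18.4, 7.3; 6.00: 18.0, 11.7
- alder (time / min: L / %, Q / %): 0.667: 7.7, 0.7; 1.00: 10.4, 0.9; 2.00: 16.5, 3.0; 3.00: 19.4, 5.1; 5.00: 21.7, 10.2; 8.00: 20.3, 17.7
- maple (time / min: L / %, Q / %): 1.33: 10.7, 0.7; 2.50: 14.3, 3.5; 4.00: 15.4, 6.4; 5.00: 14.7, 8.1; 6.00: 14.3, 9.9; 8.00: 12.9, 13.5

(scatter of a reading: 0.3 percentage points)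

- percentages count the Z that a species holds: one J counts as two
- the stated concentrations are those of everything mixed, before any reaction; amounts are the same in each set-up
- steps under discussion: 2 Z -> J; Z -> G; Z <-> L + D; L <-> Q
- the earlier runs were made in a closed, stirred flask

- the set-up with the highest share of L in all that became L or Q, at the outlet or at the end ("none" if the first two lie within 2 percentage points) (red / blue / ochre / teal / none)
- share of L in all that became L or Q, at the outlet or at the end, red
- share of L in all that became L or Q, at the outlet or at the end, blue
- share of L in all that became L or Q, at the outlet or at the end, ochre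
- share of L in all that became L or Q, at the outlet or at the end, teal

The first rung is the life of L on its way to Q. Early in the alder run Q stays below L, so I divide the Q gained by 3.00 min by the area under L and read a forward rate of 0.138 min⁻¹, a life of 7.25 min.

The second rung is red's 10 min, longer than that life.

The next rung is the way back. Late in the alder run Q climbs more slowly than the forward rate times mean L predicts. That gap, divided by mean Q, reads as a back rate of 0.0284 min⁻¹, a back time of 35.2 min. It is a rough reading, a difference of near numbers.

The next rung is teal's 50.0 min, longer than the back time.

In a tank at steady state, Q is made from L, returns to L and leaves. Dividing these rates gives Q per L at the outlet: forward rate times residence time (a Damköhler number), over one plus back rate times residence time. Z does not appear in it. This gives 1.07 for red and 2.85 for teal, the tank ratio I carry, so my shares are 48.2% and 26.0%.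

Running the ash readings on to 10 min, with Q at its last climb and L at the alder run's late fall, gives L 16.1% and Q 20.5%, a share of 44.0% for blue and ochre. I commit to red, ahead by 4.2 percentage points against a margin of 2 points.

The forecast names red, with 45.5% for red, 41.5% for blue, 41.5% for ochre and 17% for teal, on “a reverse step that is weak at best”, bounded by 0.02 per minute. My teal share stands above its figure.

    2 Z → J (k = 0.00512 L mol⁻¹ s⁻¹)
    Z → G (k = 7.61 × 10⁻⁶ s⁻¹)
    Z ⇌ L + D (K = 0.360 M, k = 0.00219 s⁻¹)
    L ⇌ Q (K = 5.35, k = 0.00229 s⁻¹)

Red gives 47.8%, blue and ochre 43.4% each, and teal 25.0%, so red comes first. L turns to Q at 0.137 min⁻¹ and Q returns at 0.0257 min⁻¹, a back time of 38.9 min, longer than red's 10 min and shorter than teal's 50.0 min. My tank ratios 1.07 and 2.85 stand against Q per L of 1.09 in red and 3.00 in teal.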